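The C9–C10 bond of ring B is the disconnection on which the route rests. A cobalt hydride adds a hydrogen atom to C20 of an exocyclic C10=C20 alkene on a preformed ring A. The tertiary C10 radical closes ring B 6-endo onto C9 of the C8=C9 chain alkene, and loss of a C17 hydrogen leaves the C8(17) methylene. One operation makes the trans-decalin, the C9 and C10 centres and the exocyclic alkene, exploiting the array of C10 quaternary methyl, C9–H and C8=C17. The precursor is a monocycle carrying the C4 and C5 centres, joined at C6–C7 to the C7–C9/C11–C17 chain of (R)-linalool; its initiating alkene is deliberately 1,1-disubstituted so that initiation is chemoselective.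

Key step: step 14

Remark: atoms are labelled C1–C20 by labdane numbering of the target, which is (4S,5R,9S,10R,13R).
Assumption: the (R,R)-antipode of the TADDOL catalyst is taken to give the 4S cycloadduct in step 4; if the facial sense is the reverse, the (S,S)-antipode is used and nothing else changes.

Step 1
Reactants: 1 (R)-linalool [(3R)-3,7-dimethylocta-1,6-dien-3-ol]
Product: 2 (3R)-3,7-dimethyl-3-(triethylsilyloxy)octa-1,6-diene
Conditions: TESOTf, 2,6-lutidine, CH2Cl2, −78 to 0 °C
Reagents that add atoms: triethylsilyl trifluoromethanesulfonate, CC[Si](CC)(CC)OS(=O)(=O)C(F)(F)F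
Why: O-silylation of a tertiary alcohol with a silyl triflate and a hindered pyridine base is reliable and does not touch the C13–O bond, so the linalool centre (C13) passes on unchanged.

Step 2
Reactants: 2 (3R)-3,7-dimethyl-3-(triethylsilyloxy)octa-1,6-diene
Product: 3 (2E,6R)-2,6-dimethyl-6-(triethylsilyloxy)octa-2,7-dien-1-ol
Conditions: SeO2 (0.3 equiv), t-BuOOH (3 equiv), salicylic acid (10 mol %), CH2Cl2, rt
Reagents that add atoms: tert-butyl hydroperoxide, CC(C)(C)OO (its oxygen is passed on by selenium dioxide, O=[Se]=O)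
Why: Riley allylic oxidation (ene reaction, then [2,3]-sigmatropic shift) of a trisubstituted alkene should hydroxylate the methyl group trans to the chain, the future C7, with the E geometry kept, while the vinyl group, which has no allylic hydrogen, is left alone.

Step 3
Reactants: 3 (2E,6R)-2,6-dimethyl-6-(triethylsilyloxy)octa-2,7-dien-1-ol
Product: 4 (3R,6E)-8-bromo-3,7-dimethyl-3-(triethylsilyloxy)octa-1,6-diene
Conditions: CBr4, PPh3, CH2Cl2, 0 °C
Reagents that add atoms: carbon tetrabromide, BrC(Br)(Br)Br
Why: Appel bromination converts the primary allylic alcohol into the bromide by SN2 displacement of the alkoxyphosphonium ion under neutral conditions that keep the alkene geometry and the tertiary silyl ether.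

Step 4
Reactants: 5 (E)-3-(tert-butyldimethylsilyloxy)-N,N-dimethylbuta-1,3-dien-1-amine; 6 methacrolein
Product: 9 (S)-4-(hydroxymethyl)-4-methylcyclohex-2-en-1-one, via cycloadduct aldehyde 7 (not isolated), via amino alcohol 8 (not isolated)
Conditions: (4R,5R)-2,2-dimethyl-α,α,α′,α′-tetra(1-naphthyl)-1,3-dioxolane-4,5-dimethanol (1-naphthyl-TADDOL, 20 mol %), toluene, −80 °C; then LiAlH4, Et2O, −78 °C to rt; then aq HF, MeCN, 0 °C to rt
Reagents that add atoms: none
Why: Hydrogen-bond-catalysed Diels–Alder reaction in which the chiral diol should bind the formyl oxygen of 6 and screen one face, so that the aminosiloxydiene adds with its amino-bearing terminus to the substituted carbon of 6 and sets the quaternary C4 centre, after which LiAlH4 reduces only the aldehyde and HF hydrolyses the silyl enol ether and expels dimethylamine (E1cB) to unveil the enone.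

Step 5
Reactants: 9 (S)-4-(hydroxymethyl)-4-methylcyclohex-2-en-1-one
Product: 10 (S)-4-[(tert-butyldiphenylsilyloxy)methyl]-4-methylcyclohex-2-en-1-one
Conditions: TBDPSCl, imidazole, DMF, rt
Reagents that add atoms: tert-butylchlorodiphenylsilane, CC(C)(C)[Si](Cl)(c1ccccc1)c1ccccc1
Why: Silylation of the primary neopentyl alcohol with a silyl chloride and imidazole is routine, and this group is chosen because it survives the base, the organolithium and the acid of steps 9 to 11.

Step 6
Reactants: 10 (S)-4-[(tert-butyldiphenylsilyloxy)methyl]-4-methylcyclohex-2-en-1-one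
Product: 11 (S)-4-[(tert-butyldiphenylsilyloxy)methyl]-2-iodo-4-methylcyclohex-2-en-1-one
Conditions: I2, pyridine, CH2Cl2, rt
Reagents that add atoms: iodine, II
Why: α-Iodination of a cyclohexenone by pyridine addition, iodination of the enolate and elimination is an established reaction of 4,4-disubstituted enones and installs both the handle for C20 and a large α-substituent for the next step.

Step 7
Reactants: 11 (S)-4-[(tert-butyldiphenylsilyloxy)methyl]-2-iodo-4-methylcyclohex-2-en-1-one
Product: 12 (1R,4S)-4-[(tert-butyldiphenylsilyloxy)methyl]-2-iodo-4-methylcyclohex-2-en-1-ol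
Conditions: (S)-2-methyl-CBS-oxazaborolidine (20 mol %), BH3·SMe2, THF, −20 °C
Reagents that add atoms: none
Why: Corey–Bakshi–Shibata reduction in which the iodoalkenyl arm acts as the large group, so the (S)-catalyst should deliver hydride to the α face of the carbonyl and give the 1R carbinol with its hydroxyl cis to the C19 arm, under catalyst control because the C4 centre is remote.

Step 8
Reactants: 12 (1R,4S)-4-[(tert-butyldiphenylsilyloxy)methyl]-2-iodo-4-methylcyclohex-2-en-1-ol
Product: 13 (1R,4S)-4-[(tert-butyldiphenylsilyloxy)methyl]-4-methyl-2-[(trimethylsilyl)methyl]cyclohex-2-en-1-ol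
Conditions: Me3SiCH2MgCl (3 equiv), Pd(PPh3)4 (5 mol %), THF, 50 °C
Reagents that add atoms: (trimethylsilyl)methylmagnesium chloride, C[Si](C)(C)C[Mg]Cl
Why: Kumada–Corriu coupling of an alkenyl iodide with (trimethylsilyl)methylmagnesium chloride under zerovalent palladium is a standard route to allylsilanes, tolerates the hydroxyl group as its magnesium alkoxide and introduces C20.

Step 9
Reactants: 13 (1R,4S)-4-[(tert-butyldiphenylsilyloxy)methyl]-4-methyl-2-[(trimethylsilyl)methyl]cyclohex-2-en-1-ol
Product: 14 tributyl({[(1R,4S)-4-[(tert-butyldiphenylsilyloxy)methyl]-4-methyl-2-[(trimethylsilyl)methyl]cyclohex-2-en-1-yl]oxy}methyl)stannane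
Conditions: KH, THF, 0 °C; then Bu3SnCH2I, rt
Reagents that add atoms: tributyl(iodomethyl)stannane, CCCC[Sn](CCCC)(CCCC)CI
Why: Williamson alkylation of the potassium alkoxide with the reactive iodomethylstannane gives the stannylmethyl ether needed for the sigmatropic step, with no change at C1.

Step 10
Reactants: 14 tributyl({[(1R,4S)-4-[(tert-butyldiphenylsilyloxy)methyl]-4-methyl-2-[(trimethylsilyl)methyl]cyclohex-2-en-1-yl]oxy}methyl)stannane
Product: 16 [(1S,6S)-6-[(tert-butyldiphenylsilyloxy)methyl]-6-methyl-2-[(trimethylsilyl)methyl]cyclohex-2-en-1-yl]methanol, via lithiomethyl ether 15 (not isolated)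
Conditions: n-BuLi, THF, −78 to −40 °C; aq NH4Cl
Reagents that add atoms: none
Why: Still–Wittig [2,3]-sigmatropic rearrangement in which tin–lithium exchange gives the α-alkoxy carbanion, which shifts suprafacially across C1–C10–C5, so that C6 is delivered to C5 on the β face that held the oxygen (cis to C19, H-5 α) while the alkene moves to C1=C10.

Step 11
Reactants: 16 [(1S,6S)-6-[(tert-butyldiphenylsilyloxy)methyl]-6-methyl-2-[(trimethylsilyl)methyl]cyclohex-2-en-1-yl]methanol
Product: 17 [(1R,2S)-2-[(tert-butyldiphenylsilyloxy)methyl]-2-methyl-6-methylidenecyclohexyl]methanol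
Conditions: CF3CO2H (3 equiv), CH2Cl2, −20 °C; aq NaHCO3
Reagents that add atoms: none
Why: Protodesilylation of an allylsilane (SE2′), in which protonation at C1 is followed by loss of silicon from the β-silyl cation, places the alkene at C10=C20 under kinetic control and so turns the ring alkene into the 1,1-disubstituted isomer that the key step needs.

Step 12
Reactants: 17 [(1R,2S)-2-[(tert-butyldiphenylsilyloxy)methyl]-2-methyl-6-methylidenecyclohexyl]methanol
Product: 18 tert-butyl{[(1S,2R)-2-(bromomethyl)-1-methyl-3-methylidenecyclohexyl]methoxy}diphenylsilane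
Conditions: CBr4, PPh3, CH2Cl2, 0 °C to rt
Reagents that add atoms: carbon tetrabromide, BrC(Br)(Br)Br
Why: Appel bromination of the primary alcohol proceeds by SN2 displacement at C6 under neutral conditions that leave the exocyclic alkene and the silyl ether alone.

Step 13
Reactants: 18 tert-butyl{[(1S,2R)-2-(bromomethyl)-1-methyl-3-methylidenecyclohexyl]methoxy}diphenylsilane; 4 (3R,6E)-8-bromo-3,7-dimethyl-3-(triethylsilyloxy)octa-1,6-diene
Product: 20 (3R,6E)-9-[(1R,2S)-2-[(tert-butyldiphenylsilyloxy)methyl]-2-methyl-6-methylidenecyclohexyl]-3,7-dimethyl-3-(triethylsilyloxy)nona-1,6-diene (key-step precursor; 9,10-seco-labda-8,10(20),14-triene-13,19-diol as its 13-TES 19-TBDPS bis-silyl ether), via Grignard reagent 19 (not isolated)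
Conditions: Mg, THF, 40 °C; then 4 (1.3 equiv), Li2CuCl4 (5 mol %), THF, −78 to 0 °C
Reagents that add atoms: none
Why: Magnesium insertion gives the primary Grignard reagent, and its copper-catalysed coupling with the primary allylic bromide under Li2CuCl4 conditions should take the direct (α) course with retention of the E alkene, joining C6 to C7.

Step 14
Reactants: 20 (3R,6E)-9-[(1R,2S)-2-[(tert-butyldiphenylsilyloxy)methyl]-2-methyl-6-methylidenecyclohexyl]-3,7-dimethyl-3-(triethylsilyloxy)nona-1,6-diene
Product: 21 (4S,5R,9S,10R,13R)-labda-8(17),14-diene-13,19-diol as its 13-triethylsilyl 19-tert-butyldiphenylsilyl bis-ether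
Conditions: Co(salen)Cl (salen = N,N′-bis(3,5-di-tert-butylsalicylidene)-1,2-cyclohexanediaminate; 5 mol %), PhSiH3 (10 mol %), benzene (0.02 M), 22 °C, argon
Reagents that add atoms: none
Why: Proposed new method: a cobalt hydride, formed from the chloride of trivalent cobalt and a substoichiometric charge of PhSiH3, should transfer a hydrogen atom to the terminal C20 of the 1,1-disubstituted ring alkene to give the tertiary C10 radical, which adds to C9 of the C8=C9 alkene, and the resulting tertiary C8 radical hands a C17 hydrogen back to divalent cobalt, which releases the C8(17) methylene and regenerates the hydride, so that the step is an isomerisation with no stoichiometric reagent. The closest known reactions are cobalt–salen hydrogen-atom-transfer cycloisomerisations of simple dienes initiated at terminal alkenes and the second ring closure of titanocene-mediated epoxypolyene cyclisations, which runs through this same C10 radical and ends in the same exocyclic alkene. Ring B closes 6-endo-trig, because attack at the CH terminus C9 gives a tertiary radical whereas 5-exo attack at the fully substituted C8 would have to join two quaternary carbons. C10 is set by the resident C5 centre through a chair transition state with the C5 tether equatorial, which puts the forming C9–C10 bond equatorial and the C20 methyl axial (trans fusion, methyl β), and C9 is set by the E geometry of the alkene, which keeps C11 equatorial in that chair (C9–H α). The step needs hydrogen delivery to C10=C20 ahead of C14=C15 and C8=C9, and the exocyclic placement of the initiating alkene is what secures it: 1,1-disubstituted alkenes are the most reactive class toward cobalt hydrides, the trisubstituted chain alkene is the least, and the vinyl group is a monosubstituted alkene on a fully substituted, silyloxy-bearing carbon, although 5-exo addition of its C14 radical to C9 remains the main competing path. The other exposures are return of a C1 hydrogen before cyclisation and re-entry of the product alkene, to be held down by low silane loading, short contact time and the preference of the bulky cobalt complex for the unhindered methyl hydrogens, while the neutral conditions leave the tertiary allylic silyl ether intact.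

Step 15
Reactants: 21 (4S,5R,9S,10R,13R)-labda-8(17),14-diene-13,19-diol 13-triethylsilyl 19-tert-butyldiphenylsilyl bis-ether
Product: 22 (4S,5R,9S,10R,13R)-labda-8(17),14-diene-13,19-diol
Conditions: TBAF (5 equiv), THF, 50 °C
Reagents that add atoms: none
Why: Fluoride cleaves both silicon–oxygen bonds (the tertiary triethylsilyl ether and the neopentyl TBDPS ether) without affecting the alkenes or any stereocentre.

Step 16
Reactants: 22 (4S,5R,9S,10R,13R)-labda-8(17),14-diene-13,19-diol
Product: 23 (4S,5R,9S,10R,13R)-13-hydroxylabda-8(17),14-dien-19-yl (E)-2-methylbut-2-enoate (target, CNP0313179.1)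
Conditions: tigloyl chloride (1.5 equiv), Et3N, 4-(dimethylamino)pyridine (20 mol %), CH2Cl2, 0 °C to rt
Reagents that add atoms: tigloyl chloride [(E)-2-methylbut-2-enoyl chloride], C/C=C(\C)C(=O)Cl
Why: Nucleophile-catalysed acylation with the acid chloride should esterify only the primary C19 hydroxyl, because the tertiary allylic C13 hydroxyl is far too hindered to react under these conditions and the amine base keeps the medium free of acid.

Compound list
1 | (R)-linalool, (3R)-3,7-dimethylocta-1,6-dien-3-ol | C=C[C@](C)(O)CCC=C(C)C | starting material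
2 | (3R)-3,7-dimethyl-3-(triethylsilyloxy)octa-1,6-diene | C=C[C@](C)(O[Si](CC)(CC)CC)CCC=C(C)C | intermediate
3 | (2E,6R)-2,6-dimethyl-6-(triethylsilyloxy)octa-2,7-dien-1-ol | C=C[C@](C)(O[Si](CC)(CC)CC)CC/C=C(\C)CO | intermediate
4 | (3R,6E)-8-bromo-3,7-dimethyl-3-(triethylsilyloxy)octa-1,6-diene | C=C[C@](C)(O[Si](CC)(CC)CC)CC/C=C(\C)CBr | intermediate
5 | (E)-3-(tert-butyldimethylsilyloxy)-N,N-dimethylbuta-1,3-dien-1-amine | CN(C)/C=C/C(=C)O[Si](C)(C)C(C)(C)C | starting material
6 | methacrolein, 2-methylprop-2-enal | CC(=C)C=O | starting material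
7 | (1S,2R)-4-(tert-butyldimethylsilyloxy)-2-(dimethylamino)-1-methylcyclohex-3-ene-1-carbaldehyde (endo cycloadduct) | O=C[C@@]1(C)CCC(O[Si](C)(C)C(C)(C)C)=C[C@H]1N(C)C | intermediate
8 | [(1S,2R)-4-(tert-butyldimethylsilyloxy)-2-(dimethylamino)-1-methylcyclohex-3-en-1-yl]methanol | OC[C@@]1(C)CCC(O[Si](C)(C)C(C)(C)C)=C[C@H]1N(C)C | intermediate
9 | (S)-4-(hydroxymethyl)-4-methylcyclohex-2-en-1-one | O=C1CC[C@](C)(CO)C=C1 | intermediate
10 | (S)-4-[(tert-butyldiphenylsilyloxy)methyl]-4-methylcyclohex-2-en-1-one | O=C1CC[C@](C)(CO[Si](c2ccccc2)(c2ccccc2)C(C)(C)C)C=C1 | intermediate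
11 | (S)-4-[(tert-butyldiphenylsilyloxy)methyl]-2-iodo-4-methylcyclohex-2-en-1-one | O=C1CC[C@](C)(CO[Si](c2ccccc2)(c2ccccc2)C(C)(C)C)C=C1I | intermediate
12 | (1R,4S)-4-[(tert-butyldiphenylsilyloxy)methyl]-2-iodo-4-methylcyclohex-2-en-1-ol | O[C@@H]1CC[C@](C)(CO[Si](c2ccccc2)(c2ccccc2)C(C)(C)C)C=C1I | intermediate
13 | (1R,4S)-4-[(tert-butyldiphenylsilyloxy)methyl]-4-methyl-2-[(trimethylsilyl)methyl]cyclohex-2-en-1-ol | O[C@@H]1CC[C@](C)(CO[Si](c2ccccc2)(c2ccccc2)C(C)(C)C)C=C1C[Si](C)(C)C | intermediate
14 | tributylstannylmethyl ether of 13 (configuration 1R,4S) | CCCC[Sn](CCCC)(CCCC)CO[C@@H]1CC[C@](C)(CO[Si](c2ccccc2)(c2ccccc2)C(C)(C)C)C=C1C[Si](C)(C)C | intermediate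
15 | lithiomethyl ether of 13 (configuration 1R,4S) | [Li]CO[C@@H]1CC[C@](C)(CO[Si](c2ccccc2)(c2ccccc2)C(C)(C)C)C=C1C[Si](C)(C)C | intermediate
16 | [(1S,6S)-6-[(tert-butyldiphenylsilyloxy)methyl]-6-methyl-2-[(trimethylsilyl)methyl]cyclohex-2-en-1-yl]methanol | OC[C@@H]1C(C[Si](C)(C)C)=CCC[C@]1(C)CO[Si](c2ccccc2)(c2ccccc2)C(C)(C)C | intermediate
17 | [(1R,2S)-2-[(tert-butyldiphenylsilyloxy)methyl]-2-methyl-6-methylidenecyclohexyl]methanol | OC[C@@H]1C(=C)CCC[C@]1(C)CO[Si](c2ccccc2)(c2ccccc2)C(C)(C)C | intermediate
18 | tert-butyl{[(1S,2R)-2-(bromomethyl)-1-methyl-3-methylidenecyclohexyl]methoxy}diphenylsilane | BrC[C@@H]1C(=C)CCC[C@]1(C)CO[Si](c2ccccc2)(c2ccccc2)C(C)(C)C | intermediate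
19 | Grignard reagent of 18, {[(1R,2S)-2-[(tert-butyldiphenylsilyloxy)methyl]-2-methyl-6-methylidenecyclohexyl]methyl}magnesium bromide | Br[Mg]C[C@@H]1C(=C)CCC[C@]1(C)CO[Si](c2ccccc2)(c2ccccc2)C(C)(C)C | intermediate
20 | (3R,6E)-9-[(1R,2S)-2-[(tert-butyldiphenylsilyloxy)methyl]-2-methyl-6-methylidenecyclohexyl]-3,7-dimethyl-3-(triethylsilyloxy)nona-1,6-diene (key-step precursor) | C=C[C@](C)(O[Si](CC)(CC)CC)CC/C=C(\C)CC[C@@H]1C(=C)CCC[C@]1(C)CO[Si](c2ccccc2)(c2ccccc2)C(C)(C)C | intermediate
21 | (4S,5R,9S,10R,13R)-labda-8(17),14-diene-13,19-diol 13-triethylsilyl 19-tert-butyldiphenylsilyl bis-ether (key-step product) | C=C[C@](C)(O[Si](CC)(CC)CC)CC[C@H]1C(=C)CC[C@H]2[C@@](C)(CO[Si](c3ccccc3)(c3ccccc3)C(C)(C)C)CCC[C@]12C | intermediate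
22 | (4S,5R,9S,10R,13R)-labda-8(17),14-diene-13,19-diol | C=C[C@](C)(O)CC[C@H]1C(=C)CC[C@H]2[C@@](C)(CO)CCC[C@]12C | intermediate
23 | (4S,5R,9S,10R,13R)-13-hydroxylabda-8(17),14-dien-19-yl (E)-2-methylbut-2-enoate | C=C[C@](C)(O)CC[C@H]1C(=C)CC[C@H]2[C@@](C)(COC(=O)/C(C)=C/C)CCC[C@]12C | target

Total step count: 16. Longest linear sequence: 13 steps (steps 4 to 16); the chain branch (steps 1 to 3) joins at step 13.

Steps most likely to fail

1. Step 14 (the step that carries the new method). What may go wrong: hydrogen-atom delivery to the vinyl terminus C15 followed by 5-exo closure of the C14 radical onto C9; return of a C1 hydrogen before cyclisation, which moves the initiating alkene into the ring where it no longer reacts; or renewed hydrogen-atom transfer to the product with drift of the C8 alkene into ring B. The fallback uses known chemistry, the titanocene radical closure, sets out from alcohol 17 and bromide 4 and comes back at 21. Alcohol 17 is converted with PhSSPh and PBu3 into the phenyl sulfide F1. mCPBA then oxidises sulfur and epoxidises the only alkene to give the spiro-epoxy sulfone F2. Its α-sulfonyl carbanion (n-BuLi, THF–HMPA, −78 °C) is alkylated at C6 with 4 to give the chain-bearing epoxy sulfone F3. Na(Hg) with Na2HPO4 in MeOH removes the sulfonyl group and gives the 10,20-epoxide F4, which is 20 with its C10=C20 alkene replaced by an oxirane. Cp2TiCl (trivalent titanium, made from Cp2TiCl2 and Mn in THF) opens the oxirane homolytically to the same tertiary C10 radical, which closes ring B 6-endo and is terminated by titanium-mediated loss of a C17 hydrogen, giving the 20-hydroxy bicycle F5. The neopentyl C20 hydroxyl is then removed by Barton–McCombie deoxygenation through the S-methyl xanthate F6 (NaH, CS2, MeI; then Bu3SnH, AIBN, toluene, 110 °C), which gives 21.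

2. Step 10. What may go wrong: the lithiated ether may undergo [1,2]-shift or be protonated before it can bond to C5, which is flanked by the quaternary C4. The fallback sets out from alcohol 13 and comes back at 16. PhNCO gives the N-phenylcarbamate F7. Deprotonation and treatment with the cuprate made from (i-PrO)Me2SiCH2MgCl and CuI leads to carbamate-directed syn-SN2′ substitution, which delivers the silylmethyl group to C5 on the β face and gives the alkoxysilane F8. Tamao–Fleming oxidation (H2O2, KF, KHCO3, THF–MeOH) then converts the C6–Si bond into the C6 hydroxyl of 16.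

3. Step 13. What may go wrong: Wurtz coupling or homoallyl–cyclopropylcarbinyl scrambling during magnesium insertion, and leakage of the copper-catalysed substitution to γ-attack (SN2′) on the allylic bromide. The fallback sets out from bromide 18 and bromide 4 and comes back at 20. PhSO2Na in DMF at 70 °C converts 18 into the phenyl sulfone F9. Its carbanion (n-BuLi, THF, −78 °C) is alkylated at C6 by 4 to give the coupled sulfone F10 as a mixture at C6. Reductive desulfonylation with Na(Hg) and Na2HPO4 in MeOH then gives 20.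

Further compounds
F1 | step 14 | phenyl sulfide of 17, tert-butyl{[(1S,2R)-1-methyl-3-methylidene-2-(phenylsulfanylmethyl)cyclohexyl]methoxy}diphenylsilane | c3ccccc3SC[C@@H]1C(=C)CCC[C@]1(C)CO[Si](c2ccccc2)(c2ccccc2)C(C)(C)C
F2 | step 14 | spiro-epoxy sulfone: 10,20-epoxide of the C6 phenyl sulfone of ring A (C4 and C5 as in 17, mixture at C10) | O=S(=O)(c3ccccc3)C[C@@H]1C4(CO4)CCC[C@]1(C)CO[Si](c2ccccc2)(c2ccccc2)C(C)(C)C
F3 | step 14 | chain-bearing epoxy sulfone: 20 with a 10,20-epoxide in place of C10=C20 and a phenylsulfonyl group on C6 (mixture at C6 and C10) | C=C[C@](C)(O[Si](CC)(CC)CC)CC/C=C(\C)CC(S(=O)(=O)c3ccccc3)[C@@H]1C4(CO4)CCC[C@]1(C)CO[Si](c2ccccc2)(c2ccccc2)C(C)(C)C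
F4 | step 14 | 10,20-epoxide corresponding to 20 (mixture at C10) | C=C[C@](C)(O[Si](CC)(CC)CC)CC/C=C(\C)CC[C@@H]1C4(CO4)CCC[C@]1(C)CO[Si](c2ccccc2)(c2ccccc2)C(C)(C)C
F5 | step 14 | 20-hydroxy derivative of 21, (13R)-labda-8(17),14-diene-13,19,20-triol 13-triethylsilyl 19-tert-butyldiphenylsilyl bis-ether | C=C[C@](C)(O[Si](CC)(CC)CC)CC[C@H]1C(=C)CC[C@H]2[C@@](C)(CO[Si](c3ccccc3)(c3ccccc3)C(C)(C)C)CCC[C@]12CO
F6 | step 14 | S-methyl xanthate of F5 at O-20 | C=C[C@](C)(O[Si](CC)(CC)CC)CC[C@H]1C(=C)CC[C@H]2[C@@](C)(CO[Si](c3ccccc3)(c3ccccc3)C(C)(C)C)CCC[C@]12COC(=S)SC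
F7 | step 10 | N-phenylcarbamate of 13 (configuration 1R,4S) | O=C(Nc3ccccc3)O[C@@H]1CC[C@](C)(CO[Si](c2ccccc2)(c2ccccc2)C(C)(C)C)C=C1C[Si](C)(C)C
F8 | step 10 | 16 with the C6 hydroxyl replaced by an isopropoxydimethylsilyl group | CC(C)O[Si](C)(C)C[C@@H]1C(C[Si](C)(C)C)=CCC[C@]1(C)CO[Si](c2ccccc2)(c2ccccc2)C(C)(C)C
F9 | step 13 | phenyl sulfone from 18, tert-butyl{[(1S,2R)-1-methyl-3-methylidene-2-(phenylsulfonylmethyl)cyclohexyl]methoxy}diphenylsilane | O=S(=O)(c3ccccc3)C[C@@H]1C(=C)CCC[C@]1(C)CO[Si](c2ccccc2)(c2ccccc2)C(C)(C)C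
F10 | step 13 | 20 bearing a phenylsulfonyl group on C6 (mixture at C6) | C=C[C@](C)(O[Si](CC)(CC)CC)CC/C=C(\C)CC(S(=O)(=O)c3ccccc3)[C@@H]1C(=C)CCC[C@]1(C)CO[Si](c2ccccc2)(c2ccccc2)C(C)(C)C
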